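## Structural features

The target is built on a 2,5-diaryl-3,4-dimethyltetrahydrofuran (O1, C2–C5). Each of its two 3-methoxyphenyl rings is linked through its C4 oxygen to C8 of a 1-(3,4-dimethoxyphenyl)propan-1-ol arm, so four aryl rings and two three-carbon chains hang on one five-membered ring. The ring carries four contiguous stereocentres (2S,3S,4S,5R): the aryl groups are cis and the methyl groups trans, so the C2 aryl is trans and the C5 aryl cis to its neighbouring methyl. Each arm adds a vicinal pair, (7R,8S) on the C2 aryl and (7R,8R) on the C5 aryl: the same sense at C7 beside opposite senses at C8, far from the ring and from each other. The fragile parts are the two ring C–O bonds, which are p-alkoxybenzylic ethers (acid ionises them, after which C5 relaxes to the all-trans ring, and hydrogenolysis can cut them), and the C7 carbinols, which are benzylic and β to an aryloxy group. The real difficulty is stereochemical: a cis aryl/methyl pair inside a ring whose other pair is trans, and two carbinols of one configuration beside C8 centres of both configurations, which excludes substrate control for at least one arm. The key step exploits that C7 of each arm is a benzylic CH2 para to O4 of a terminal ring: once O4 is a free phenol, this position can be dehydrogenated to a p-quinone methide and hydrated, whereas C2–H and C5–H of the ring are para to etherified oxygens and cannot follow.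

## Logic of the disconnections

27 is cut at the two O–CH3 bonds on O4 of the terminal rings, giving 26. This exposes the two phenols that the key step needs and that set the arm benzylic positions apart from those of the ring. The forward methylation must touch only phenols, not the two secondary carbinols, and must not ionise C7.

26 is cut at both C7–O bonds, giving 23. Two of eight stereocentres and all oxygen at C7 disappear, and each arm becomes a 1-arylpropan-2-yl ether with one bought stereocentre. The forward step must oxidise two CH2 groups and no other benzylic position, and must add oxygen from the same face on both arms against the bias of C8 on one of them. That calls for catalyst control, here an enzyme of the 4-alkylphenol oxidase family. The O2-dependent wild-type oxidase of this family hydrates from the opposite face, and the natural enzyme with the right face is not an oxidase, so a face-inverted oxidase variant is proposed.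

23 is cut at its two O–Si bonds, giving 22. The terminal phenols are masked as silyl ethers so that they can be freed by fluoride. No hydrogenolysis or acid then comes near the ring benzylic ethers. The silyl ethers must survive organomagnesium and organolithium reagents, buffered peroxide and a Lewis acid at −78 °C.

22 is cut at C2–H, giving 21, and 21 at the C2–aryl bond, giving 19 and 10 (through 20). Each half already carries its arm, so no core phenol ever has to be differentiated or deprotected selectively. Hydride delivery to a 2-aryl oxocarbenium ion of this ring type places the aryl trans to the adjacent methyl. C2 is therefore the centre to make this way, and the cis pair C4/C5 must already be in 19. The forward steps need single addition of 20 to 19 and reduction without ionising the C5–O bond.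

19 is cut at C3–CH3, giving 17. An enolate alkylation sets C3; the methyl must enter anti to the C4 methyl and the C5 aryl, which lie on one face.

17 is cut at the lactone oxidation level and at the terminal C–O bond, giving 15 and then 13. The forward steps need anti-Markovnikov hydration of a vinyl group and oxidation of a primary alcohol in the presence of a benzylic one.

13 is cut at the bond between the carbinol carbon (future C5) and the methyl-bearing carbon (future C4), giving 9 and 11. A syn crotylation sets the cis pair and the absolute configuration of the ring in one step. The catalyst must choose the aldehyde face; the remote C8 centre neither helps nor hinders.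

9 is cut at its C8–O(aryl) bond, giving 8 and 5; 10 is cut likewise, giving 1 and 7. The etherifications are done on two simple phenols, with inversion, and not on a core bisphenol. The forward step must be a clean SN2 reaction without elimination to the propenylarene.

5 and 7 are cut at the aryl–CH2 bond, giving 3 and 4 or 6. C8 is bought as propylene oxide of either hand; attack must occur only at the CH2 carbon. One batch of 3 serves both openings.

3 is cut at C–Mg, giving 2, and 2 is cut at O–Si, giving 1.

## Other disconnections considered

Alternative 1: The ring is cut at O1–C5 and C2–C3, leading to 4-(benzyloxy)-3-methoxybenzaldehyde A3 and the trans cyclopropane diester A2 (aryl on the carbon that becomes C5, methyl on the carbon that becomes C4).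
- Forward step: Sn(OTf)2 would activate the diester; the aldehyde oxygen would open the three-membered ring at the benzylic carbon with inversion, and the malonate carbon would close onto the oxocarbenium carbon to give A1 with the aryl groups cis.
- In its favour: ring, two bonds and the 2,5-cis relation in one catalytic step; an electron-rich aldehyde is a good partner; A1 already carries two different phenol protecting groups.
- Against it here: a 3,4-dioxygenated aryl donor makes A2 prone to ionise at the benzylic carbon before capture, which would erode both enantiomeric purity and the cis C4/C5 relation. The extra methyl slows the annulation. An enantioselective route to A2 is itself unsolved. C3 of A1 carries two esters that must become one methyl of defined configuration (loss of one ester, reduction, deoxygenation). The arms would then be attached to the two phenols in turn, with a debenzylation next to the ring benzylic ethers.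
- Comparison: in ring construction the alternative is the better plan (one step against aryl addition plus reduction). In security of C4/C5 and of the absolute configuration the chosen plan is stronger, since it rests on a catalyst-controlled crotylation. In step economy the ester-to-methyl detour and the late, stepwise arm attachment make the alternative longer. It does not address the C7 carbinols and would need step 14 or a ketone reduction as well.

Alternative 2: The ring is cut at O1–C2, leading to the open-chain phenol alcohol A5 with C3, C4 and C5 in place.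
- Forward step: anodic two-electron oxidation of the free guaiacyl ring of A5 would make C2 electrophilic (quinone methide stage), and the C5 hydroxyl would trap it to give A4.
- In its favour: it uses the same feature as the chosen key step (a benzylic position para to a free phenol), on which the two plans are equal. It needs only current. Phenols are oxidised at far lower potential than the aryl ethers present. Closure should place the C2 aryl trans to the C3 methyl, as the target needs. A4 has one phenol free. Intramolecular capture at this oxidation stage is closer to established practice than an evolved oxidase, and on precedent for its key step the alternative is the better plan.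
- Against it: phenoxyl radical coupling at the free ortho position, capture by solvent, and loss of a proton from C3 all compete. A4 is itself a phenol para to a benzylic C–H and can be oxidised again. A5 needs three contiguous centres on an open chain, in no fewer steps than 19 needs. Because the C2 aryl must be a free phenol, its arm cannot be in place, so arms are attached after ring formation with extra protecting-group steps.
- Comparison: worse in convergence and step count for this target; like alternative 1 it leaves the C7 carbinols unsolved.

Alternative 3: The C3–CH3 and C4–CH3 bonds are cut, leading to the (S)-butenolide A6.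
- Forward step: Me2CuLi would add to A6 anti to the aryl group, and the enolate would be methylated with MeI anti to the new methyl to give the all-trans lactone A7.
- In its favour: two stereocentres from one by 1,2-induction in one flask, with cheap reagents and a short route to A6.
- Against it: H5 of A6 is benzylic and vinylogously α to the carbonyl, so the basic conditions may racemise it, and the benzylic allylic C–O bond is open to reductive cleavage by the cuprate. More important, A7 carries the aryl that is trans to its neighbouring methyl (C2), so the remaining aryl must end cis to the C4 methyl. Aryllithium addition to A7 followed by hydride reduction would be expected to give the trans arrangement (all-trans ring). The second aryl would therefore have to enter as a carbon nucleophile on the C5 oxocarbenium ion after reduction of the lactone by one level and activation, which adds steps.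
- Comparison: up to the dimethyl lactone the alternative is the equal of the chosen plan in step count, and its double anti induction is at least as reliable as steps 7 and 10. From the lactone to the ring the chosen plan is shorter and better matched stereochemically, because it puts the cis pair into 19 and lets hydride make the trans pair. The alternative again needs late, sequential arm attachment.

Key step: step 14

Remark on locants and shorthand: O1 and C2–C5 are the tetrahydrofuran atoms; C7 and C8 are the benzylic and the oxygen-bearing carbon of each arm. ArR = 3-methoxy-4-{[(2R)-1-(3-methoxy-4-triisopropylsilyloxyphenyl)propan-2-yl]oxy}phenyl; ArS = the same group with (2S).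

Assumption: an oxidase variant that accepts 23 is taken to be obtainable by directed evolution of vanillyl alcohol oxidase; it is not a catalogue enzyme.

## Route

Step 1
Reactants: 1 4-bromo-2-methoxyphenol
Product: 2 (4-bromo-2-methoxyphenoxy)triisopropylsilane
Conditions: i-Pr3SiCl, imidazole, DMF, rt
Reagents that add atoms: chlorotriisopropylsilane, CC(C)[Si](Cl)(C(C)C)C(C)C
Why: Silylation of a phenol (substitution at silicon). The triisopropylsilyl ether withstands the organometallic, buffered peroxide and cold Lewis acid steps and leaves with fluoride, so no hydrogenolysis is needed near the ring benzylic ethers.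

Step 2
Reactants: 2 (4-bromo-2-methoxyphenoxy)triisopropylsilane
Product: 3 [3-methoxy-4-(triisopropylsilyloxy)phenyl]magnesium bromide (THF solution, titrated and divided into two portions)
Conditions: Mg turnings, I2 (crystal), THF, 45 °C
Reagents that add atoms: magnesium, [Mg]
Why: Grignard formation by insertion of magnesium into the aryl C–Br bond; the silyl and methyl ethers are inert, and one stock solution supplies both epoxide openings.

Step 3
Reactants: 3 [3-methoxy-4-(triisopropylsilyloxy)phenyl]magnesium bromide, 4 (S)-propylene oxide
Product: 5 (2S)-1-[3-methoxy-4-(triisopropylsilyloxy)phenyl]propan-2-ol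
Conditions: 3 (THF solution), CuI (10 mol%), 4, −30 → 0 °C; aq. NH4Cl
Reagents that add atoms: none
Why: Copper-catalysed opening of a terminal epoxide by a Grignard reagent at the CH2 carbon. The stereocentre is not touched, so (S) is carried over.

Step 4
Reactants: 3 [3-methoxy-4-(triisopropylsilyloxy)phenyl]magnesium bromide, 6 (R)-propylene oxide
Product: 7 (2R)-1-[3-methoxy-4-(triisopropylsilyloxy)phenyl]propan-2-ol
Conditions: 3 (THF solution), CuI (10 mol%), 6, −30 → 0 °C; aq. NH4Cl
Reagents that add atoms: none
Why: Same copper-catalysed epoxide opening as step 3 with the other enantiomer; (R) is carried over.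

Step 5
Reactants: 8 vanillin (4-hydroxy-3-methoxybenzaldehyde), 5 (2S)-1-[3-methoxy-4-(triisopropylsilyloxy)phenyl]propan-2-ol
Product: 9 3-methoxy-4-{[(2R)-1-(3-methoxy-4-triisopropylsilyloxyphenyl)propan-2-yl]oxy}benzaldehyde
Conditions: PPh3, DIAD, THF, 0 °C → rt
Reagents that add atoms: none
Why: Mitsunobu etherification; the para-formyl phenol is acidic enough to be a good pronucleophile. Displacement at C8 is SN2 with inversion, (S)-alcohol to (R)-ether, which becomes C8 of the C5-aryl arm.

Step 6
Reactants: 1 4-bromo-2-methoxyphenol, 7 (2R)-1-[3-methoxy-4-(triisopropylsilyloxy)phenyl]propan-2-ol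
Product: 10 4-bromo-2-methoxy-1-{[(2S)-1-(3-methoxy-4-triisopropylsilyloxyphenyl)propan-2-yl]oxy}benzene
Conditions: PPh3, DIAD, toluene, 0 °C → rt
Reagents that add atoms: none
Why: Mitsunobu etherification with inversion, (R)-alcohol to (S)-ether, which becomes C8 of the C2-aryl arm.

Step 7
Reactants: 9 3-methoxy-4-{[(2R)-1-(3-methoxy-4-triisopropylsilyloxyphenyl)propan-2-yl]oxy}benzaldehyde, 11 (Z)-crotylboronic acid pinacol ester
Product: 13 (1R,2S)-1-ArR-2-methylbut-3-en-1-ol, via pinacol borate ester 12 (not isolated)
Conditions: (R)-3,3′-bis(2,4,6-triisopropylphenyl)-1,1′-binaphthyl-2,2′-diyl hydrogen phosphate (5 mol%), 4 Å molecular sieves, toluene, −30 °C; aq. NaHCO3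
Reagents that add atoms: none
Why: Chiral phosphoric acid-catalysed crotylboration of an aryl aldehyde through a closed six-membered chair transition state: the (Z)-boronate gives the syn adduct (the future cis C4-methyl/C5-aryl pair) and the acid selects the re face to give (1R). The (R)-acid is the hand expected to give (R)-carbinols from benzaldehyde-type substrates; the configuration of 13 would be confirmed by Mosher ester analysis before material is carried forward, and the (S)-acid is equally available.

Step 8
Reactants: 13 (1R,2S)-1-ArR-2-methylbut-3-en-1-ol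
Product: 15 (1R,2S)-1-ArR-2-methylbutane-1,4-diol, via bis(9-BBN) adduct 14 (not isolated)
Conditions: 9-BBN (2.5 equiv), THF, 0 °C → rt; then aq. NaOAc, 30% H2O2, 0 °C → rt
Reagents that add atoms: hydrogen peroxide, OO
Why: Anti-Markovnikov hydroboration–oxidation of a monosubstituted alkene; the free hydroxyl consumes one equivalent of borane, hence the excess. No stereocentre is formed or touched, and buffered peroxide spares the aryl silyl ethers.

Step 9
Reactants: 15 (1R,2S)-1-ArR-2-methylbutane-1,4-diol
Product: 17 (4S,5R)-5-ArR-4-methyldihydrofuran-2(3H)-one, via lactol 16 (not isolated)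
Conditions: TEMPO (2,2,6,6-tetramethylpiperidin-1-oxyl, 20 mol%), PhI(OAc)2 (2.5 equiv), CH2Cl2, rt
Reagents that add atoms: none
Why: Oxoammonium-catalysed oxidative lactonisation of a 1,4-diol: the primary alcohol is oxidised first, the benzylic hydroxyl captures the aldehyde as lactol 16, and this is oxidised to the lactone. C4 and C5 are not involved, so the cis relation is kept.

Step 10
Reactants: 17 (4S,5R)-5-ArR-4-methyldihydrofuran-2(3H)-one
Product: 19 (3S,4S,5R)-5-ArR-3,4-dimethyldihydrofuran-2(3H)-one, via lithium enolate 18 (not isolated)
Conditions: LiN(i-Pr)2 (1.1 equiv), THF, −78 °C; MeI (3 equiv), −78 → −40 °C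
Reagents that add atoms: iodomethane, CI
Why: Lactone enolate alkylation; methyl iodide approaches the face opposite to the C4 methyl and the C5 aryl, which lie on the same side, so C3 is set trans to C4.

Step 11
Reactants: 10 4-bromo-2-methoxy-1-{[(2S)-1-(3-methoxy-4-triisopropylsilyloxyphenyl)propan-2-yl]oxy}benzene, 19 (3S,4S,5R)-5-ArR-3,4-dimethyldihydrofuran-2(3H)-one
Product: 21 (3S,4S,5R)-2-ArS-5-ArR-3,4-dimethyltetrahydrofuran-2-ol (hemiketal as a C2 epimer mixture), via aryllithium 20 (not isolated)
Conditions: 10, n-BuLi (1.1 equiv), THF, −78 °C; then 19 (0.9 equiv), −78 °C; aq. NH4Cl at −78 °C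
Reagents that add atoms: none
Why: Bromine–lithium exchange followed by single addition of an aryllithium to a lactone; the tetrahedral lithium alkoxide persists at −78 °C, so no ketone is released before the quench. The step joins the two halves, each with its arm; C2 is not yet defined.

Step 12
Reactants: 21 (3S,4S,5R)-2-ArS-5-ArR-3,4-dimethyltetrahydrofuran-2-ol
Product: 22 (2S,3S,4S,5R)-2-ArS-5-ArR-3,4-dimethyltetrahydrofuran
Conditions: Et3SiH (3 equiv), BF3·OEt2 (2 equiv), CH2Cl2, −78 °C; Et3N, then aq. NaHCO3, −78 °C → rt
Reagents that add atoms: none
Why: Reductive deoxygenation of a cyclic hemiketal through the 2-aryl oxocarbenium ion (ionic hydrogenation). In the envelope with the C4 methyl pseudoequatorial, hydride enters C2 from the inside face, trans to the C4 methyl and the C5 aryl and cis to the C3 methyl; this places the C2 aryl trans to the C3 methyl and cis to the C5 aryl, the outcome known for hemiketals of this substitution pattern. Low temperature and a cold basic quench keep the C5–O bond from ionising.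

Step 13
Reactants: 22 (2S,3S,4S,5R)-2-ArS-5-ArR-3,4-dimethyltetrahydrofuran
Product: 23 (2S,3S,4S,5R)-2-(4-{[(2S)-1-(4-hydroxy-3-methoxyphenyl)propan-2-yl]oxy}-3-methoxyphenyl)-5-(4-{[(2R)-1-(4-hydroxy-3-methoxyphenyl)propan-2-yl]oxy}-3-methoxyphenyl)-3,4-dimethyltetrahydrofuran (7-deoxy bisphenol)
Conditions: Bu4NF (2.5 equiv), THF, 0 °C; aq. NH4Cl
Reagents that add atoms: none
Why: Fluoride cleavage of aryl silyl ethers, driven by Si–F bond formation; neutral towards the ring benzylic ethers and the alkyl aryl ethers.

Step 14
Reactants: 23 7-deoxy bisphenol
Product: 26 (2S,3S,4S,5R)-2-(4-{[(1R,2S)-1-hydroxy-1-(4-hydroxy-3-methoxyphenyl)propan-2-yl]oxy}-3-methoxyphenyl)-5-(4-{[(1R,2R)-1-hydroxy-1-(4-hydroxy-3-methoxyphenyl)propan-2-yl]oxy}-3-methoxyphenyl)-3,4-dimethyltetrahydrofuran, via C2-arm monocarbinol 24 (not isolated), via C5-arm monocarbinol 25 (not isolated)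
Conditions: evolved vanillyl alcohol oxidase variant (flavin enzyme, Asp170Ser/Thr457Glu background), O2 (air), catalase, KH2PO4/K2HPO4 buffer pH 7.5, 15% v/v DMSO, 25 °C
Reagents that add atoms: water, O
Why: Proposed new method: each terminal 4-hydroxy-3-methoxybenzyl group binds as its phenolate, C7 passes a hydride to N5 of the flavin, the enzyme-bound p-quinone methide takes up water at C7 and O2 reoxidises the flavin to H2O2 (destroyed by catalase); the arms react in separate cycles, through 24 or 25. The closest known reaction type is the enantioselective benzylic hydroxylation of 4-ethyl- and 4-propylphenol and their 2-methoxy analogues by vanillyl alcohol oxidase and p-cresol methylhydroxylase; a C8 aryloxy substituent of this size has no precedent, hence the evolved variant. No ring is closed. Each new stereocentre, C7 of the C2-aryl arm and C7 of the C5-aryl arm, is set by the active site, which fixes the face of the planar methide that water can reach. The (7R) centres needed correspond in space to (S)-1-(4-hydroxyphenyl)alkanols (C8 outranks the aryl here), the face opposite to that of wild-type vanillyl alcohol oxidase; p-cresol methylhydroxylase has that face but is a flavocytochrome that does not use O2, so the variant is built on the oxidase double mutant in which the catalytic aspartate is moved to the other side of the substrate. Both arms need the same face although C8 is S on one and R on the other, so catalyst control has to override the neighbouring centre. Chemoselectivity is secured by the substrate: only a benzylic C–H para to a free phenol can give up hydride, so C2–H and C5–H of the ring, para to etherified oxygens, are inert. The step also needs hydration to outrun loss of H8 from the methide and a second dehydrogenation of the carbinol to a ketone, which the variant and a stop at full consumption of 23, 24 and 25 have to ensure.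

Step 15
Reactants: 26 bis(4-O-demethyl) target
Product: 27 (2S,3S,4S,5R)-2-(4-{[(1R,2S)-1-(3,4-dimethoxyphenyl)-1-hydroxypropan-2-yl]oxy}-3-methoxyphenyl)-5-(4-{[(1R,2R)-1-(3,4-dimethoxyphenyl)-1-hydroxypropan-2-yl]oxy}-3-methoxyphenyl)-3,4-dimethyltetrahydrofuran (target, CNP0116650.9)
Conditions: MeI (3 equiv), K2CO3 (4 equiv), acetone, rt
Reagents that add atoms: iodomethane, CI
Why: Williamson methylation of phenols; carbonate deprotonates the phenols but not the secondary alcohols. Room temperature avoids loss of hydroxide from the p-hydroxybenzyl carbinols, so C7 is not scrambled.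

## Compound list

1 | 4-bromo-2-methoxyphenol | COc1cc(Br)ccc1O | starting material
2 | (4-bromo-2-methoxyphenoxy)triisopropylsilane | COc1cc(Br)ccc1O[Si](C(C)C)(C(C)C)C(C)C | intermediate
3 | [3-methoxy-4-(triisopropylsilyloxy)phenyl]magnesium bromide | COc1cc([Mg]Br)ccc1O[Si](C(C)C)(C(C)C)C(C)C | intermediate
4 | (S)-propylene oxide | C[C@H]1CO1 | starting material
5 | (2S)-1-[3-methoxy-4-(triisopropylsilyloxy)phenyl]propan-2-ol | C[C@H](O)Cc1ccc(O[Si](C(C)C)(C(C)C)C(C)C)c(OC)c1 | intermediate
6 | (R)-propylene oxide | C[C@@H]1CO1 | starting material
7 | (2R)-1-[3-methoxy-4-(triisopropylsilyloxy)phenyl]propan-2-ol | C[C@@H](O)Cc1ccc(O[Si](C(C)C)(C(C)C)C(C)C)c(OC)c1 | intermediate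
8 | vanillin | COc1cc(C=O)ccc1O | starting material
9 | 3-methoxy-4-{[(2R)-1-(3-methoxy-4-triisopropylsilyloxyphenyl)propan-2-yl]oxy}benzaldehyde | O=Cc1ccc(O[C@H](C)Cc2ccc(O[Si](C(C)C)(C(C)C)C(C)C)c(OC)c2)c(OC)c1 | intermediate
10 | 4-bromo-2-methoxy-1-{[(2S)-1-(3-methoxy-4-triisopropylsilyloxyphenyl)propan-2-yl]oxy}benzene | Brc1ccc(O[C@@H](C)Cc2ccc(O[Si](C(C)C)(C(C)C)C(C)C)c(OC)c2)c(OC)c1 | intermediate
11 | (Z)-crotylboronic acid pinacol ester, 2-[(2Z)-but-2-en-1-yl]-4,4,5,5-tetramethyl-1,3,2-dioxaborolane | C/C=C\CB1OC(C)(C)C(C)(C)O1 | starting material
12 | pinacol borate ester of 13 | CC1(C)OB(OC1(C)C)O[C@@H](c1ccc(O[C@H](C)Cc2ccc(O[Si](C(C)C)(C(C)C)C(C)C)c(OC)c2)c(OC)c1)[C@@H](C)C=C | intermediate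
13 | (1R,2S)-1-ArR-2-methylbut-3-en-1-ol (syn) | O[C@@H](c1ccc(O[C@H](C)Cc2ccc(O[Si](C(C)C)(C(C)C)C(C)C)c(OC)c2)c(OC)c1)[C@@H](C)C=C | intermediate
14 | O,C-bis(9-borabicyclo[3.3.1]nonan-9-yl) adduct of 13 | B1(C2CCCC1CCC2)O[C@@H](c1ccc(O[C@H](C)Cc2ccc(O[Si](C(C)C)(C(C)C)C(C)C)c(OC)c2)c(OC)c1)[C@@H](C)CCB1C2CCCC1CCC2 | intermediate
15 | (1R,2S)-1-ArR-2-methylbutane-1,4-diol | O[C@@H](c1ccc(O[C@H](C)Cc2ccc(O[Si](C(C)C)(C(C)C)C(C)C)c(OC)c2)c(OC)c1)[C@@H](C)CCO | intermediate
16 | (4S,5R)-5-ArR-4-methyltetrahydrofuran-2-ol (lactol, both C2 epimers) | O1[C@@H](c2ccc(O[C@H](C)Cc3ccc(O[Si](C(C)C)(C(C)C)C(C)C)c(OC)c3)c(OC)c2)[C@@H](C)CC1O | intermediate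
17 | (4S,5R)-5-ArR-4-methyldihydrofuran-2(3H)-one (cis) | O1[C@@H](c2ccc(O[C@H](C)Cc3ccc(O[Si](C(C)C)(C(C)C)C(C)C)c(OC)c3)c(OC)c2)[C@@H](C)CC1=O | intermediate
18 | lithium enolate of 17 | O1[C@@H](c2ccc(O[C@H](C)Cc3ccc(O[Si](C(C)C)(C(C)C)C(C)C)c(OC)c3)c(OC)c2)[C@@H](C)C=C1O[Li] | intermediate
19 | (3S,4S,5R)-5-ArR-3,4-dimethyldihydrofuran-2(3H)-one (3,4-trans, 4,5-cis) | O1[C@@H](c2ccc(O[C@H](C)Cc3ccc(O[Si](C(C)C)(C(C)C)C(C)C)c(OC)c3)c(OC)c2)[C@@H](C)[C@H](C)C1=O | intermediate
20 | aryllithium from 10, (3-methoxy-4-{[(2S)-1-(3-methoxy-4-triisopropylsilyloxyphenyl)propan-2-yl]oxy}phenyl)lithium | [Li]c1ccc(O[C@@H](C)Cc2ccc(O[Si](C(C)C)(C(C)C)C(C)C)c(OC)c2)c(OC)c1 | intermediate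
21 | (3S,4S,5R)-2-ArS-5-ArR-3,4-dimethyltetrahydrofuran-2-ol (hemiketal, both C2 epimers) | O1[C@@H](c2ccc(O[C@H](C)Cc3ccc(O[Si](C(C)C)(C(C)C)C(C)C)c(OC)c3)c(OC)c2)[C@@H](C)[C@H](C)C1(O)c2ccc(O[C@@H](C)Cc3ccc(O[Si](C(C)C)(C(C)C)C(C)C)c(OC)c3)c(OC)c2 | intermediate
22 | (2S,3S,4S,5R)-2-ArS-5-ArR-3,4-dimethyltetrahydrofuran | CC(C)[Si](C(C)C)(C(C)C)Oc1ccc(C[C@H](C)Oc2ccc([C@H]3O[C@@H](c4ccc(O[C@H](C)Cc5ccc(O[Si](C(C)C)(C(C)C)C(C)C)c(OC)c5)c(OC)c4)[C@@H](C)[C@@H]3C)cc2OC)cc1OC | intermediate
23 | 7-deoxy bisphenol (name as in step 13) | Oc1ccc(C[C@H](C)Oc2ccc([C@H]3O[C@@H](c4ccc(O[C@H](C)Cc5ccc(O)c(OC)c5)c(OC)c4)[C@@H](C)[C@@H]3C)cc2OC)cc1OC | intermediate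
24 | C2-arm monocarbinol (23 with (7R)-OH on the arm of the C2 aryl only) | Oc1ccc([C@@H](O)[C@H](C)Oc2ccc([C@H]3O[C@@H](c4ccc(O[C@H](C)Cc5ccc(O)c(OC)c5)c(OC)c4)[C@@H](C)[C@@H]3C)cc2OC)cc1OC | intermediate
25 | C5-arm monocarbinol (23 with (7R)-OH on the arm of the C5 aryl only) | Oc1ccc(C[C@H](C)Oc2ccc([C@H]3O[C@@H](c4ccc(O[C@H](C)[C@H](O)c5ccc(O)c(OC)c5)c(OC)c4)[C@@H](C)[C@@H]3C)cc2OC)cc1OC | intermediate
26 | bis(4-O-demethyl) target (name as in step 14) | Oc1ccc([C@@H](O)[C@H](C)Oc2ccc([C@H]3O[C@@H](c4ccc(O[C@H](C)[C@H](O)c5ccc(O)c(OC)c5)c(OC)c4)[C@@H](C)[C@@H]3C)cc2OC)cc1OC | intermediate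
27 | target CNP0116650.9 (name as in step 15) | COc1ccc([C@@H](O)[C@H](C)Oc2ccc([C@H]3O[C@@H](c4ccc(O[C@H](C)[C@H](O)c5ccc(OC)c(OC)c5)c(OC)c4)[C@@H](C)[C@@H]3C)cc2OC)cc1OC | target

## Step count and least certain steps

Total: 15 steps. Longest linear sequence: 13 steps (1, 2, 3, 5, 7, 8, 9, 10, 11, 12, 13, 14, 15).

**Step 14 (key step, proposed new method).**
- Most likely failure: no turnover, because the active site of this enzyme family is a closed pocket sized for small 4-alkylphenols and 23 carries a large aryloxy group on C8.
- Next most likely: loss of H8 from the bound methide (which destroys C8), further dehydrogenation of the new carbinol to an aryl ketone, stalling after the first arm, or hydration from the wrong face on the arm whose C8 opposes the enzyme.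
- Fallback in known chemistry, from 23 back to 27, separating oxidation from stereocontrol:
  - 23 is treated with DDQ (4.2 equiv) in wet 1,4-dioxane at 0 °C → rt. Phenols are oxidised by this quinone much faster than aryl ethers, and only the amount needed for the two arms is used. Each arm passes through methide and carbinol to the 4-hydroxyaryl ketone, giving the 7,7′-dioxo bisphenol F1. Hydration of a β-aryloxy methide in acidic water is faster than its tautomerisation and no base is present, so C8 should hold.
  - Me3SiCHN2 in toluene–MeOH methylates the now more acidic phenols without base to give the 7,7′-dioxo dimethyl ether F2.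
  - Corey–Bakshi–Shibata reduction ((R)-2-methyl-CBS-oxazaborolidine, BH3·SMe2, THF, −20 °C; the hand is chosen on the premise that the aryl group is the larger substituent) sets both C7 centres (R) under reagent control and gives 27 directly, bypassing 26.

**Step 12.**
- Most likely failure: hydride delivery from the other face, because the C3 methyl next to the reacting carbon opposes inside attack; or BF3-promoted ionisation of the C5–O bond, which would epimerise the cis aryl/methyl pair towards the all-trans ring.
- Fallback from 21 back to 22, closing the ring by C–O bond formation and not by hydride delivery: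
  - 21 is silylated as its open hydroxy ketone tautomer (t-BuMe2SiCl, imidazole, DMF) to give the C5-O-silyl ketone F3.
  - NaBH4 (MeOH, 0 °C) gives the C2 carbinol F4 as a mixture of epimers.
  - MsCl/Et3N (CH2Cl2, −20 → 0 °C) turns the p-alkoxybenzylic carbinol into a leaving group that ionises; the C5 oxygen closes the ring and loses its silyl group, giving 22.
  - The cationic closure places the C2 aryl trans to the C3 methyl, and C5 is never ionised because its oxygen stays attached throughout.

**Step 7.**
- Most likely failure: insufficient enantioselectivity or the unexpected hand with this electron-rich aldehyde, or erosion of the syn preference if the (Z)-boronate isomerises. An error is not lost silently: the (R) centre of the arm turns the wrong enantiomeric series into diastereomers that can be detected and removed at 13 or 17.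
- Fallback from 9 to 13, stoichiometric reagent control in place of catalyst control: (Z)-crotyldiisopinocampheylborane, made from cis-2-butene, KOt-Bu/n-BuLi and (+)-B-methoxydiisopinocampheylborane (the borane from (−)-α-pinene) with BF3·OEt2 in THF at −78 °C, with NaBO3 work-up. This reagent attacks the re face of aryl aldehydes and gives 13 directly.

**Step 6.**
- Most likely failure: 1 is less acidic than 8, so the activated alcohol may eliminate towards the conjugated propenylarene or alkylate the hydrazide before it is displaced.
- Fallback from 5 to 10, forming the bond on the aryl side of the oxygen so that C8 is untouched: CuI (10 mol%), 3,4,7,8-tetramethyl-1,10-phenanthroline, Cs2CO3, toluene, 90 °C couples 5 (the (S)-alcohol, now with retention) with 4-bromo-1-iodo-2-methoxybenzene F5 at the C–I bond (Ullmann-type etherification) to give 10.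

## Further compounds

F1 | step 14 | 7,7′-dioxo bisphenol, (2S,3S,4S,5R)-2-(4-{[(2S)-1-(4-hydroxy-3-methoxyphenyl)-1-oxopropan-2-yl]oxy}-3-methoxyphenyl)-5-(4-{[(2R)-1-(4-hydroxy-3-methoxyphenyl)-1-oxopropan-2-yl]oxy}-3-methoxyphenyl)-3,4-dimethyltetrahydrofuran | Oc1ccc(C(=O)[C@H](C)Oc2ccc([C@H]3O[C@@H](c4ccc(O[C@H](C)C(=O)c5ccc(O)c(OC)c5)c(OC)c4)[C@@H](C)[C@@H]3C)cc2OC)cc1OC
F2 | step 14 | 7,7′-dioxo dimethyl ether (F1 with both phenols methylated) | COc1ccc(C(=O)[C@H](C)Oc2ccc([C@H]3O[C@@H](c4ccc(O[C@H](C)C(=O)c5ccc(OC)c(OC)c5)c(OC)c4)[C@@H](C)[C@@H]3C)cc2OC)cc1OC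
F3 | step 12 | C5-O-silyl ketone, (2S,3S,4R)-1-ArS-4-ArR-4-(tert-butyldimethylsilyloxy)-2,3-dimethylbutan-1-one | CC(C)(C)[Si](C)(C)O[C@@H](c1ccc(O[C@H](C)Cc2ccc(O[Si](C(C)C)(C(C)C)C(C)C)c(OC)c2)c(OC)c1)[C@@H](C)[C@H](C)C(=O)c1ccc(O[C@@H](C)Cc2ccc(O[Si](C(C)C)(C(C)C)C(C)C)c(OC)c2)c(OC)c1
F4 | step 12 | C2 carbinol, (2S,3S,4R)-1-ArS-4-ArR-4-(tert-butyldimethylsilyloxy)-2,3-dimethylbutan-1-ol (both C1 epimers) | CC(C)(C)[Si](C)(C)O[C@@H](c1ccc(O[C@H](C)Cc2ccc(O[Si](C(C)C)(C(C)C)C(C)C)c(OC)c2)c(OC)c1)[C@@H](C)[C@H](C)C(O)c1ccc(O[C@@H](C)Cc2ccc(O[Si](C(C)C)(C(C)C)C(C)C)c(OC)c2)c(OC)c1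
F0 | step 7 | none | none
F5 | step 6 | 4-bromo-1-iodo-2-methoxybenzene | COc1cc(Br)ccc1I
A1 | alternative 1 | dimethyl 2,5-cis-2-(4-benzyloxy-3-methoxyphenyl)-5-(4-allyloxy-3-methoxyphenyl)-4-methyltetrahydrofuran-3,3-dicarboxylate | c1ccccc1COc2ccc([C@H]3O[C@@H](c4ccc(OCC=C)c(OC)c4)[C@@H](C)C3(C(=O)OC)C(=O)OC)cc2OC
A2 | alternative 1 | dimethyl (2S,3R)-2-(4-allyloxy-3-methoxyphenyl)-3-methylcyclopropane-1,1-dicarboxylate (trans) | COC(=O)C1(C(=O)OC)[C@H](c2ccc(OCC=C)c(OC)c2)[C@H]1C
A3 | alternative 1 | 4-(benzyloxy)-3-methoxybenzaldehyde | COc1cc(C=O)ccc1OCc1ccccc1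
A4 | alternative 2 | (2S,3S,4S,5R)-2-(4-hydroxy-3-methoxyphenyl)-5-(4-tert-butyldimethylsilyloxy-3-methoxyphenyl)-3,4-dimethyltetrahydrofuran | Oc1ccc([C@H]2O[C@@H](c3ccc(O[Si](C)(C)C(C)(C)C)c(OC)c3)[C@@H](C)[C@@H]2C)cc1OC
A5 | alternative 2 | (1R,2S,3R)-1-(4-tert-butyldimethylsilyloxy-3-methoxyphenyl)-4-(4-hydroxy-3-methoxyphenyl)-2,3-dimethylbutan-1-ol | O[C@@H](c1ccc(O[Si](C)(C)C(C)(C)C)c(OC)c1)[C@@H](C)[C@H](C)Cc1ccc(O)c(OC)c1
A6 | alternative 3 | (S)-5-(4-benzyloxy-3-methoxyphenyl)furan-2(5H)-one | COc1cc([C@H]2OC(=O)C=C2)ccc1OCc1ccccc1
A7 | alternative 3 | (3S,4S,5S)-5-(4-benzyloxy-3-methoxyphenyl)-3,4-dimethyldihydrofuran-2(3H)-one (all-trans) | c1ccccc1COc2ccc([C@H]3OC(=O)[C@@H](C)[C@@H]3C)cc2OC
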